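(The data are calculated for an exercise; noise was put on by code.)

Which of cedar and maple ends with the longer chains, and how long are they? The two flasks differ in free monomer, with the same pre-initiator and impurity.

all flasks: pre-initiator 1.4 mM; impurity 0.14 mM
- green: free monomer 38 mM; run made earlier
- teal: free monomer 110 mM; run made earlier
- cedar: free monomer 27 mM; time 30 h
- maple: free monomer 80 mM; time 30 h

| run | time / h | monomer in chains / % | free monomer / % |
|---|---|---|---|
| green | 5.00 | 9.7 | 88.3 |
| green | 10.0 | 42.0 | 60.4 |
| green | 15.0 | 67.8 | 34.9 |
| green | 20.0 | 84.5 | 15.9 |
| teal | 2.50 | 1.8 | 99.4 |
| teal | 8.00 | 27.2 | 72.2 |
| teal | 15.0 | 67.5 | 32.1 |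
| teal | 20.0 | 84.4 | 15.3 |

(readings scatter by 1 percentage point)

- the average divides the monomer in chains by the number of chains begun, living and dead together
- the numbers in the tables scatter by 1 percentage point (one standard deviation)
- the earlier runs do not show the number of chains; that part of a forecast is a guess

- which of the two ends with the longer chains by the average number of monomer units in a chain (chains begun, living or dead) ("neither" if they lie within 10 %) (cedar / maple / neither)
- average number of monomer units in a chain (chains begun, living or dead) at the end, cedar
- average number of monomer units in a chain (chains begun, living or dead) at the end, maple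

Teal holds 2.89 times the free monomer of green, yet at 15.0 h they have 67.8 % and 67.5 % in chains, equal within the scatter of 1 percentage point. So in these runs the share reacted by a given time does not follow the charge. Green has 15.9 % free monomer left at 20.0 h, so we count the charge as reacted by 30 h.

The bench rule is one chain per pre-initiator charged, which gives 19.3 for cedar and 57.1 for maple. Its border is the ratio of impurity to pre-initiator: here it is 10.0 %, of the size of the margin of 10 % set on the comparison, so we do not pass over the impurity. We take the capture of initiator by impurity as fast and finished early, with the impurity as limiting reagent of that step. What this leaves free is 1.26 mM, the pre-initiator charged less the impurity charged: the chain budget. Fully drawn, it gives 21.4 for cedar and 63.5 for maple. Green's slow start, 9.7 % in chains at 5.00 h, warns that some budget may stay undrawn at 30 h, and then the lengths stand above these. The budget is the same in both flasks, and maple's excess of free monomer over cedar, 196 %, is larger than the margin, so we say maple.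

The forecast also says maple, with 23 for cedar and 68 for maple, holding that “the impurity eats the first 0.14 mM” and taking about 1.15 mM of chains. Its lengths stand above ours.

The flask gives maple, with 24.4 for cedar and 68.9 for maple.

    free monomer + initiator → living end + monomer in chains (k = 130 M⁻¹ h⁻¹)
    free monomer + living end → monomer in chains + living end, rate k2*[living end]*[free monomer] (k = 150 M⁻¹ h⁻¹)
    pre-initiator ⇌ initiator (K = 0.520, k = 0.0910 h⁻¹)
    initiator + impurity → spent initiator (k = 3.30 × 10⁵ M⁻¹ h⁻¹)

At 30.0 h cedar holds 1.07 mM of living ends, which is 84.7 % of its chain budget, while 10.8 % of its pre-initiator charge is still there. A neighbouring flask like cedar but with 0.35 mM of pre-initiator has a chain budget of 0.210 mM, and the same share of that is 0.178 mM. That flask holds 0.183 mM of living ends at 30.0 h, with chains averaging 54.3 units.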